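**Plan**

1. Retrosynthesis: the acid goes back to its methyl ester, and the methyl on C7 (carbon 2 of the side chain) to a CH2–O–acyl group. The target thereby becomes a bicyclic lactone in which the carboxyl carbon and the C7 methyl carbon are joined through oxygen.
2. This lactone is cut at two dioxolane bonds at once, C4–C3 and O–C5, into a silylperoxycarbenium ion at C3 and a 1,1-disubstituted alkene (C4=C5) held in one ester. The ester is cut into a chain alcohol and a peroxyketal acid, and the alcohol at its C7–allyl bond.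
3. Enabling feature: C3 with its methyl, carboxymethyl and peroxy oxygen is an acetoacetate carbon at the peroxyketal level, and C4–C5 with the C5 methyl is an isobutene unit. The carboxymethyl arm on C3 and the side chain on C5 are cis on the 1,2-dioxolane, so a six-atom ester bridge between them (a nine-membered lactone) can span the 1,3-positions of the five-membered ring only in the wanted cis sense.
4. Forward order: asymmetric alkylation and reduction give the chain alcohol; ozonolysis in methanol and silylation give the peroxyketal acid; esterification joins them. The annulation closes first the nine-membered lactone (C–C) and then the 1,2-dioxolane (C–O), and four steps take the tether out.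
5. Stereochemistry: C7 from the oxazolidinone auxiliary; C3 and C5 cis from the bridge; their sense relative to C7 from the pseudoequatorial chain on the forming ring.

Key step: step 7

Remark on the chemistry: the ketal carbon of the peroxyketal intermediates forms as both epimers and becomes planar on ionisation, so it is left undefined; C3, C4 and C5 are dioxolane locants.

Step 1
Reactants: 1 10-phenyldecanoic acid; 2 pivaloyl chloride; 3 (4S)-4-benzyl-1,3-oxazolidin-2-one
Product: 5 (4S)-4-benzyl-3-(10-phenyldecanoyl)-1,3-oxazolidin-2-one, via mixed pivalic anhydride 4 (not isolated)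
Conditions: Et3N, THF, −20 °C; then LiCl, 3, −20 °C to rt
Reagents that add atoms: none
Why: N-acylation of the oxazolidinone by a mixed anhydride (LiCl-assisted acyl transfer) is the standard loading of this auxiliary, the nucleophile attacking the less hindered carbonyl of 4.

Step 2
Reactants: 5 (4S)-4-benzyl-3-(10-phenyldecanoyl)-1,3-oxazolidin-2-one; 6 3-bromo-2-methylprop-1-ene
Product: 8 (4S)-4-benzyl-3-[(2R)-2-(2-methylprop-2-en-1-yl)-10-phenyldecanoyl]-1,3-oxazolidin-2-one, via sodium Z-enolate 7 (not isolated)
Conditions: NaN(SiMe3)2, THF, −78 °C; then 6, −78 to −40 °C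
Reagents that add atoms: none
Why: Evans asymmetric alkylation, in which the chelated Z-enolate is attacked by the allylic bromide on the face away from the benzyl group, should set the (R) centre that becomes C7.

Step 3
Reactants: 8 (4S)-4-benzyl-3-[(2R)-2-(2-methylprop-2-en-1-yl)-10-phenyldecanoyl]-1,3-oxazolidin-2-one
Product: 9 (2R)-2-(2-methylprop-2-en-1-yl)-10-phenyldecan-1-ol
Conditions: LiBH4, THF, 0 °C to rt
Reagents that add atoms: none
Why: Hydride reduction of the exocyclic imide carbonyl (reductive removal of the auxiliary) should give the primary alcohol without touching the stereocentre or the alkene, and returns 3.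

Step 4
Reactants: 10 3-methylbut-3-enoic acid
Product: 13 3-hydroperoxy-3-methoxybutanoic acid, via primary ozonide 11 (not isolated), via carbonyl oxide 12 (not isolated)
Conditions: O3, CH2Cl2/MeOH 4:1, −78 °C; N2 purge; concentrated cold
Reagents that add atoms: ozone [O-][O+]=O; methanol CO
Why: Ozonolysis in methanol (Criegee mechanism) should place the carbonyl oxide on the disubstituted carbon, where methanol traps it as the α-methoxy hydroperoxide; the new ketal centre is racemic and is erased later on ionisation.

Step 5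
Reactants: 13 3-hydroperoxy-3-methoxybutanoic acid
Product: 15 3-methoxy-3-[(triethylsilyl)peroxy]butanoic acid, via bis-silyl compound 14 (not isolated)
Conditions: Et3SiCl (2.3 equiv), imidazole, CH2Cl2, 0 °C; then aq. NaH2PO4/Na2HPO4 (pH 7)/THF, 0 °C; used at once
Reagents that add atoms: chlorotriethylsilane CC[Si](Cl)(CC)CC
Why: O-silylation of both acidic OH groups followed by selective hydrolysis, the silyl ester being far more labile than the silyl peroxide, should leave the triethylsilyl peroxide that later departs as Et3SiCl.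

Step 6
Reactants: 9 (2R)-2-(2-methylprop-2-en-1-yl)-10-phenyldecan-1-ol; 15 3-methoxy-3-[(triethylsilyl)peroxy]butanoic acid
Product: 16 (2R)-2-(2-methylprop-2-en-1-yl)-10-phenyldecyl 3-methoxy-3-[(triethylsilyl)peroxy]butanoate
Conditions: DCC, DMAP (cat.), CH2Cl2, 0 °C
Reagents that add atoms: none
Why: Steglich esterification joins the unhindered primary alcohol and the acid under neutral conditions that should ionise neither the ketal nor the silyl peroxide.

Step 7
Reactants: 16 (2R)-2-(2-methylprop-2-en-1-yl)-10-phenyldecyl 3-methoxy-3-[(triethylsilyl)peroxy]butanoate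
Product: 19 (1R,6R,8R)-1,8-dimethyl-6-(8-phenyloctyl)-4,9,10-trioxabicyclo[6.2.1]undecan-3-one, via silylperoxycarbenium ion 17 (not isolated), via lactone tertiary cation 18 (not isolated)
Conditions: SnCl4 (1.2 equiv), CH2Cl2, −78 °C, 16 added by syringe pump over 8 h (at most 1 mM); then aq. NaHCO3
Reagents that add atoms: none
Why: Proposed new method: SnCl4 removes the methoxy group of 16 to give silylperoxycarbenium ion 17, the 1,1-disubstituted alkene attacks its carbon through the unsubstituted CH2 terminus (Markovnikov) to give tertiary cation 18, and the silylated peroxy oxygen captures that cation with loss of Et3SiCl; the closest known reaction is the intermolecular SnCl4-mediated [3+2] annulation of triethylsilyl peroxyketals with 1,1-disubstituted alkenes, which has not been run through an ester tether. The nine-membered lactone closes by a 9-endo-trig cation–olefin cyclisation (C–C bond), and the 1,2-dioxolane by transannular 1,3-capture of the cation by oxygen (C–O bond), a five-membered closure between two centres the ring already holds close. The two new quaternary centres must be cis because the six-atom ester bridge cannot span trans positions of a five-membered ring, which puts the carboxymethyl arm and the side-chain CH2 on one face and the two methyl groups on the other. Their sense relative to the existing (R) centre is expected to follow from the 8-phenyloctyl chain taking a pseudoequatorial place on the forming ring, which sets the silylperoxy group, and hence the peroxide bridge, on the face away from the chain and leads to the (1R,8R) lactone; the other cis isomer (1S,6R,8S), if formed, is a rigid diastereomer that should separate on silica. The step needs cyclisation to win over oligomerisation, proton loss from 18 and chloride capture, which slow addition into cold dilute SnCl4 and the high rate of cation–alkene capture are meant to secure.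

Step 8
Reactants: 19 (1R,6R,8R)-1,8-dimethyl-6-(8-phenyloctyl)-4,9,10-trioxabicyclo[6.2.1]undecan-3-one
Product: 20 methyl 2-[(3R,5R)-5-[(2R)-2-(hydroxymethyl)-10-phenyldecyl]-3,5-dimethyl-1,2-dioxolan-3-yl]acetate
Conditions: NaOMe (cat.), MeOH, 0 °C
Reagents that add atoms: methanol CO
Why: Methoxide-catalysed transesterification (lactone methanolysis) should be driven by relief of medium-ring strain and by solvent methanol, the fully substituted peroxide having no α-hydrogen for base-induced cleavage.

Step 9
Reactants: 20 methyl 2-[(3R,5R)-5-[(2R)-2-(hydroxymethyl)-10-phenyldecyl]-3,5-dimethyl-1,2-dioxolan-3-yl]acetate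
Product: 21 methyl 2-[(3R,5R)-3,5-dimethyl-5-[(2R)-2-{[(4-methylbenzenesulfonyl)oxy]methyl}-10-phenyldecyl]-1,2-dioxolan-3-yl]acetate
Conditions: TsCl, pyridine, DMAP (cat.), CH2Cl2, 0 °C to rt
Reagents that add atoms: 4-methylbenzenesulfonyl chloride Cc1ccc(cc1)S(=O)(=O)Cl
Why: Sulfonylation of the primary alcohol (tosylate formation) turns the oxygen of the former tether into a leaving group without touching the peroxide.

Step 10
Reactants: 21 methyl 2-[(3R,5R)-3,5-dimethyl-5-[(2R)-2-{[(4-methylbenzenesulfonyl)oxy]methyl}-10-phenyldecyl]-1,2-dioxolan-3-yl]acetate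
Product: 22 methyl 2-[(3R,5R)-3,5-dimethyl-5-[(2R)-2-methyl-10-phenyldecyl]-1,2-dioxolan-3-yl]acetate
Conditions: NaBH4, DMSO, 60 °C
Reagents that add atoms: none
Why: SN2 displacement of the primary tosylate by hydride in a dipolar aprotic solvent should turn CH2OTs into the C7 methyl group under conditions that a methyl ester and a tertiary dialkyl peroxide are expected to survive.

Step 11
Reactants: 22 methyl 2-[(3R,5R)-3,5-dimethyl-5-[(2R)-2-methyl-10-phenyldecyl]-1,2-dioxolan-3-yl]acetate
Product: 24 2-[(3R,5R)-3,5-dimethyl-5-[(2R)-2-methyl-10-phenyldecyl]-1,2-dioxolan-3-yl]acetic acid, via lithium carboxylate 23 (not isolated)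
Conditions: LiOH, THF/H2O, 0 °C to rt; then 1 M HCl, 0 °C
Reagents that add atoms: lithium hydroxide [Li+].[OH-]
Why: Saponification of the methyl ester (BAc2 hydrolysis) and cold acidification should give the acid, the peroxide carbons carrying no hydrogen that base could remove.

**Compound list**

1 | 10-phenyldecanoic acid | OC(=O)CCCCCCCCCc1ccccc1 | starting material
2 | pivaloyl chloride | CC(C)(C)C(=O)Cl | starting material
3 | (4S)-4-benzyl-1,3-oxazolidin-2-one | O=C1N[C@@H](Cc2ccccc2)CO1 | starting material
4 | mixed anhydride of 10-phenyldecanoic acid and pivalic acid | CC(C)(C)C(=O)OC(=O)CCCCCCCCCc1ccccc1 | intermediate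
5 | (4S)-4-benzyl-3-(10-phenyldecanoyl)-1,3-oxazolidin-2-one | O=C(CCCCCCCCCc1ccccc1)N1[C@@H](Cc2ccccc2)COC1=O | intermediate
6 | 3-bromo-2-methylprop-1-ene | C=C(C)CBr | starting material
7 | sodium (Z)-enolate of 5 | [Na+].[O-]/C(=C\CCCCCCCCc1ccccc1)N1[C@@H](Cc2ccccc2)COC1=O | intermediate
8 | (4S)-4-benzyl-3-[(2R)-2-(2-methylprop-2-en-1-yl)-10-phenyldecanoyl]-1,3-oxazolidin-2-one | O=C([C@H](CCCCCCCCc1ccccc1)CC(C)=C)N1[C@@H](Cc2ccccc2)COC1=O | intermediate
9 | (2R)-2-(2-methylprop-2-en-1-yl)-10-phenyldecan-1-ol | OC[C@H](CCCCCCCCc1ccccc1)CC(C)=C | intermediate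
10 | 3-methylbut-3-enoic acid | C=C(C)CC(=O)O | starting material
11 | primary ozonide, 2-(4-methyl-1,2,3-trioxolan-4-yl)acetic acid | CC1(CC(=O)O)COOO1 | intermediate
12 | carbonyl oxide (Criegee zwitterion) of 3-oxobutanoic acid | CC(CC(=O)O)=[O+][O-] | intermediate
13 | 3-hydroperoxy-3-methoxybutanoic acid (racemic) | CC(OC)(OO)CC(=O)O | intermediate
14 | triethylsilyl 3-methoxy-3-[(triethylsilyl)peroxy]butanoate | CC(OC)(OO[Si](CC)(CC)CC)CC(=O)O[Si](CC)(CC)CC | intermediate
15 | 3-methoxy-3-[(triethylsilyl)peroxy]butanoic acid | CC(OC)(OO[Si](CC)(CC)CC)CC(=O)O | intermediate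
16 | (2R)-2-(2-methylprop-2-en-1-yl)-10-phenyldecyl 3-methoxy-3-[(triethylsilyl)peroxy]butanoate (both ketal epimers) | CC(OC)(OO[Si](CC)(CC)CC)CC(=O)OC[C@H](CCCCCCCCc1ccccc1)CC(C)=C | intermediate
17 | silylperoxycarbenium ion of 16 (methoxide removed from the ketal carbon, C=O+–OSiEt3) as its SnCl4(OMe)− salt | CC(=[O+]O[Si](CC)(CC)CC)CC(=O)OC[C@H](CCCCCCCCc1ccccc1)CC(C)=C.CO[Sn-](Cl)(Cl)(Cl)Cl | intermediate
18 | nine-membered lactone cation (new C–C bond made, tertiary carbocation at the former alkene carbon, silylperoxy group on the neighbouring quaternary carbon) as its SnCl4(OMe)− salt | C1[C@H](CCCCCCCCc2ccccc2)C[C+](C)C[C@](C)(CC(=O)O1)OO[Si](CC)(CC)CC.CO[Sn-](Cl)(Cl)(Cl)Cl | intermediate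
19 | (1R,6R,8R)-1,8-dimethyl-6-(8-phenyloctyl)-4,9,10-trioxabicyclo[6.2.1]undecan-3-one | C1[C@H](CCCCCCCCc2ccccc2)C[C@]3(C)C[C@](C)(CC(=O)O1)OO3 | intermediate
20 | methyl 2-[(3R,5R)-5-[(2R)-2-(hydroxymethyl)-10-phenyldecyl]-3,5-dimethyl-1,2-dioxolan-3-yl]acetate | OC[C@H](CCCCCCCCc1ccccc1)C[C@]1(C)C[C@](C)(CC(=O)OC)OO1 | intermediate
21 | methyl 2-[(3R,5R)-3,5-dimethyl-5-[(2R)-2-{[(4-methylbenzenesulfonyl)oxy]methyl}-10-phenyldecyl]-1,2-dioxolan-3-yl]acetate | Cc1ccc(cc1)S(=O)(=O)OC[C@H](CCCCCCCCc2ccccc2)C[C@]3(C)C[C@](C)(CC(=O)OC)OO3 | intermediate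
22 | methyl 2-[(3R,5R)-3,5-dimethyl-5-[(2R)-2-methyl-10-phenyldecyl]-1,2-dioxolan-3-yl]acetate | C[C@H](CCCCCCCCc1ccccc1)C[C@]1(C)C[C@](C)(CC(=O)OC)OO1 | intermediate
23 | lithium 2-[(3R,5R)-3,5-dimethyl-5-[(2R)-2-methyl-10-phenyldecyl]-1,2-dioxolan-3-yl]acetate | C[C@H](CCCCCCCCc1ccccc1)C[C@]1(C)C[C@](C)(CC(=O)[O-])OO1.[Li+] | intermediate
24 | 2-[(3R,5R)-3,5-dimethyl-5-[(2R)-2-methyl-10-phenyldecyl]-1,2-dioxolan-3-yl]acetic acid | C[C@H](CCCCCCCCc1ccccc1)C[C@]1(C)C[C@](C)(CC(=O)O)OO1 | target

**Step count and risks**

Total step count: 11. Longest linear sequence: 9 (steps 1, 2, 3, 6, 7, 8, 9, 10, 11).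

Steps most likely to fail:

Step 7. Closure of a nine-membered ring may lose to intermolecular oligomerisation, to proton loss from the tertiary cation or to chloride capture, and facial discrimination by the chain may be weak. The fallback is the known intermolecular annulation; it sets out from 9 and 15 and comes back at 22. Alcohol 9 is tosylated (TsCl, pyridine) to (2R)-2-(2-methylprop-2-en-1-yl)-10-phenyldecyl 4-methylbenzenesulfonate F1 and reduced with LiAlH4 in Et2O to [(9R)-9,11-dimethyldodec-11-en-1-yl]benzene F2. Acid 15 is methylated with (trimethylsilyl)diazomethane to methyl 3-methoxy-3-[(triethylsilyl)peroxy]butanoate F3. SnCl4 in CH2Cl2 at −78 °C should join F2 and F3 to methyl 2-{3,5-dimethyl-5-[(2R)-2-methyl-10-phenyldecyl]-1,2-dioxolan-3-yl}acetate as the mixture of its ring diastereomers F4, from which 22 would be separated by preparative HPLC. Steps 6 and 8 to 10 then fall away, at the price of no control over the two ring centres.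

Step 5. The silyl peroxide may be lost together with the silyl ester, or the free acid may ionise its own ketal before it is coupled. The fallback builds the peroxyketal on the ester instead; it sets out from 9 and comes back at 16. Alcohol 9 is acetoacetylated with 2,2,6-trimethyl-4H-1,3-dioxin-4-one (xylene, 140 °C) to (2R)-2-(2-methylprop-2-en-1-yl)-10-phenyldecyl 3-oxobutanoate F5. This is ketalised with HC(OMe)3/MeOH and pyridinium tosylate to (2R)-2-(2-methylprop-2-en-1-yl)-10-phenyldecyl 3,3-dimethoxybutanoate F6. Exchange with anhydrous ethereal H2O2 under the same acid at 0 °C should give (2R)-2-(2-methylprop-2-en-1-yl)-10-phenyldecyl 3-hydroperoxy-3-methoxybutanoate F7, which is silylated (Et3SiCl, imidazole) to 16.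

Step 10. At the temperature that the β-branched tosylate needs, hydride may attack the peroxide or the ester before it displaces the sulfonate. The fallback removes the oxygen at the aldehyde level; it sets out from 20 and comes back at 22. Alcohol 20 is oxidised with Dess–Martin periodinane to methyl 2-[(3R,5R)-5-[(2R)-2-formyl-10-phenyldecyl]-3,5-dimethyl-1,2-dioxolan-3-yl]acetate F8. Condensation with 4-methylbenzenesulfonohydrazide gives the tosylhydrazone methyl 2-[(3R,5R)-3,5-dimethyl-5-[(2R)-2-{[2-(4-methylbenzenesulfonyl)hydrazinylidene]methyl}-10-phenyldecyl]-1,2-dioxolan-3-yl]acetate F9. Reduction with catecholborane (CHCl3, 0 °C; then NaOAc·3H2O) should give 22 with loss of sulfinate and dinitrogen.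

**Further compounds**

F1 | step 7 | (2R)-2-(2-methylprop-2-en-1-yl)-10-phenyldecyl 4-methylbenzenesulfonate | Cc1ccc(cc1)S(=O)(=O)OC[C@H](CCCCCCCCc2ccccc2)CC(C)=C
F2 | step 7 | [(9R)-9,11-dimethyldodec-11-en-1-yl]benzene | C[C@H](CCCCCCCCc1ccccc1)CC(C)=C
F3 | step 7 | methyl 3-methoxy-3-[(triethylsilyl)peroxy]butanoate | CC(OC)(OO[Si](CC)(CC)CC)CC(=O)OC
F4 | step 7 | methyl 2-{3,5-dimethyl-5-[(2R)-2-methyl-10-phenyldecyl]-1,2-dioxolan-3-yl}acetate, mixture of ring diastereomers | C[C@H](CCCCCCCCc1ccccc1)CC1(C)CC(C)(CC(=O)OC)OO1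
F5 | step 5 | (2R)-2-(2-methylprop-2-en-1-yl)-10-phenyldecyl 3-oxobutanoate | CC(=O)CC(=O)OC[C@H](CCCCCCCCc1ccccc1)CC(C)=C
F6 | step 5 | (2R)-2-(2-methylprop-2-en-1-yl)-10-phenyldecyl 3,3-dimethoxybutanoate | CC(OC)(OC)CC(=O)OC[C@H](CCCCCCCCc1ccccc1)CC(C)=C
F7 | step 5 | (2R)-2-(2-methylprop-2-en-1-yl)-10-phenyldecyl 3-hydroperoxy-3-methoxybutanoate | CC(OC)(OO)CC(=O)OC[C@H](CCCCCCCCc1ccccc1)CC(C)=C
F8 | step 10 | methyl 2-[(3R,5R)-5-[(2R)-2-formyl-10-phenyldecyl]-3,5-dimethyl-1,2-dioxolan-3-yl]acetate | O=C[C@H](CCCCCCCCc1ccccc1)C[C@]1(C)C[C@](C)(CC(=O)OC)OO1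
F9 | step 10 | methyl 2-[(3R,5R)-3,5-dimethyl-5-[(2R)-2-{[2-(4-methylbenzenesulfonyl)hydrazinylidene]methyl}-10-phenyldecyl]-1,2-dioxolan-3-yl]acetate | Cc1ccc(cc1)S(=O)(=O)NN=C[C@H](CCCCCCCCc2ccccc2)C[C@]3(C)C[C@](C)(CC(=O)OC)OO3
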